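The runs were generated by integration from invented constants; noise was put on by code.

Wednesday's flask uses up substrate faster than Tuesday's by a factor of 2.90, more than the 2.00 by which its catalyst charge is larger. The first factor rests on the first samples, the second on the charges below.

common to all: impurity 4.8 µM

| flask | substrate | reagent | free catalyst | temperature | remark | time |
|---|---|---|---|---|---|---|
| Tuesday's | 5.0 × 10⁻⁴ M | 1.2 equiv | 2 mol% | 60 °C | run made earlier |  |
| Wednesday's | 5.0 × 10⁻⁴ M | 1.2 equiv | 4 mol% | 60 °C | run made earlier |  |
| delta | 5.0 × 10⁻⁴ M | 1.20 equiv (fed, over 1.0 min) | 2 mol% | 60 °C | all else is in the flask from the start; the feed brings no volume worth counting | 5.0 min |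
| epsilon | 5.0 × 10⁻⁴ M | 1.20 equiv | 2 mol% | 60 °C | everything together at the start | 5.0 min |
| theta | 5.0 × 10⁻⁴ M | 1.20 equiv | 2 mol% |  | everything together at the start at 40 °C, warmed to 60 °C at 1.0 min | 5.0 min |
| alpha | 5.0 × 10⁻⁴ M (in portions, 3, over 1.0 min) | 1.20 equiv | 2 mol% | 60 °C | first portion at the start, last at 1.0 min | 5.0 min |
| eta | 5.0 × 10⁻⁴ M | 1.20 equiv (fed, over 1.0 min) | 2 mol% |  | the addition at 40 °C, then warmed to 60 °C; the feed brings no volume worth counting | 5.0 min |

Tuesday's run (percent of the substrate charged)

| time / min | target / % | side product / % | substrate / % |
|---|---|---|---|
| 0.667 | 46 | 48 | 7 |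
| 1.33 | 51 | 47 | 0 |
| 2.00 | 50 | 48 | 0 |
| 2.50 | 53 | 49 | 0 |
| 3.00 | 49 | 52 | 4 |

Wednesday's run (percent of the substrate charged)

| time / s | target / % | side product / % | substrate / % |
|---|---|---|---|
| 12.0 | 57 | 22 | 19 |
| 25.0 | 73 | 23 | 2 |
| 40.0 | 76 | 28 | 2 |
| 50.0 | 76 | 23 | 0 |
| 60.0 | 76 | 26 | 0 |

(readings scatter by 2 percentage points)

- the best flask by share of target in target plus side product; "all alike" if 1.5 percentage points covers them all (delta / epsilon / theta / alpha / eta / all alike)
- share of target in target plus side product at the end, delta
- share of target in target plus side product at the end, epsilon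
- share of target in target plus side product at the end, theta
- share of target in target plus side product at the end, alpha
- share of target in target plus side product at the end, eta

- percentages count the substrate that a species holds: one side product counts as two
- released group is meant together with its crystals
- solid, in amounts per volume of the solution: crystals
- steps under discussion: catalyst intermediate C -> free catalyst + target; free catalyst + impurity -> spent catalyst; catalyst intermediate B -> released group + catalyst intermediate C; crystals <-> released group; substrate + free catalyst -> catalyst intermediate A; substrate + target -> side product; reagent + catalyst intermediate A <-> catalyst intermediate B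
- the earlier runs do not show what temperature does; that part of a forecast is a guess

1. Catalyst charge. I assume that impurity, a catalyst poison, removes free catalyst one for one. I then freeze what stays: the working catalyst, w = c(free catalyst) − c(impurity), both as charged. On Tuesday's recipe and on the new flasks, which share its charges of catalyst and impurity, it is 5.20 µM. On Wednesday's it is 15.2 µM, so by hand the rate should rise by 2.92. That comes from charges, while the 2.90 comes from scattered readings, each a mean up to a first sample, so the agreement is a rough check. The selectivity moves with it: target's share reads 51.0% at 2.00 min on Tuesday and 74.5% at 60.0 s on Wednesday. Epsilon has Tuesday's recipe, so I expect Tuesday's share.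

2. Reagent feed. With w frozen, I count the rounds of the cycle, one reagent each, in Tuesday's first sample as target plus half the side product, since one side product counts as two substrates and holds one target. That reads a turnover of 1.05 /min of the charge, as a mean up to that sample. Delta's feed brings 1.20 /min of reagent on the same scale, which is more by a factor of 1.14. With so narrow a lead of feed over turnover, I expect substrate in delta to stand beside target at least as long as in epsilon, and a share at or below epsilon's.

3. Substrate portions. In alpha one portion lasts about 0.318 min at that turnover, shorter than the 0.500 min between portions. Substrate therefore stays low beside target, and I expect alpha to be best.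

4. Temperature. The runs show nothing here, so I leave theta with epsilon and eta with delta, as a guess.

The forecast names alpha: delta 49% (42% to 55%), epsilon 51% (48% to 54%), theta 51% (43% to 59%), alpha 66% (54% to 73%), eta 49% (40% to 58%). Its ground for the winner: “Alpha keeps substrate low while catalyst stays saturated”.

    catalyst intermediate C → free catalyst + target (k = 10.3 /s, Ea = 64.0 kJ/mol)
    free catalyst + impurity → spent catalyst (k = 6.40 × 10⁶ /M/s, Ea = 23.0 kJ/mol)
    catalyst intermediate B → released group + catalyst intermediate C (k = 166 /s, Ea = 54.0 kJ/mol)
    crystals ⇌ released group, rate k4*(cs4 - [released group]) while solid is left; crystals form when [released group] > cs4 (solubility = 0.0210 mM, k = 4.38 /s)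
    substrate + free catalyst → catalyst intermediate A (k = 92300 /M/s, Ea = 24.0 kJ/mol)
    substrate + target → side product (k = 135 /M/s, Ea = 54.0 kJ/mol)
    reagent + catalyst intermediate A ⇌ catalyst intermediate B (K = 3000 /M, k = 6400 /M/s, Ea = 42.0 kJ/mol, ΔH = −61.0 kJ/mol)
    (constants at 60 °C)

Alpha comes out best at 63.5%, with delta 45.5%, epsilon 51.4%, theta 53.0% and eta 51.2%. At the end of delta, free catalyst is 52.0% of its charge and spent catalyst 48.0%, and w over the charge gives 52.0%. A neighbour of delta with 0.8 mol% of free catalyst has w = −0.800 µM, which means 16.7% of the impurity unmatched. That neighbour ends with 16.7% of its impurity left, 0% target and 94.9% of the substrate untouched.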